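## Retrosynthetic overview

1. The target is released in one acidolysis from its tert-butyl ester / TBS ether.
2. The only ring, the 5,6-dihydropyran-2-one, is closed late by an isothiourea-catalysed formal [4+2] between a γ-acyloxy crotonate aryl ester (already carrying the whole side chain) and tert-butyl 4-oxobut-2-enoate. This one step forms the C5–C6 bond and the lactone C–O bond and sets both ring stereocentres.
3. That aryl ester comes from O-alkylation of the side-chain acid with an aryl 4-bromocrotonate.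
4. The side-chain acid comes from Wittig and Doebner olefinations of (R)-2-methyl-7-oxooctanal, with C11 set by ketoreductase reduction of the methyl ketone.
5. (R)-2-Methyl-7-oxooctanal comes from Wittig chain extension and hydrogenation of (R)-4,4-dimethoxy-3-methylbutanal, whose stereocentre (the first of the route) is set by organocatalytic transfer hydrogenation of an achiral enal.

## Route

Step 1
Reactants: 1 1,1-dimethoxypropan-2-one; 2 (triphenylphosphoranylidene)acetaldehyde
Product: 3 (2E)-4,4-dimethoxy-3-methylbut-2-enal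
Conditions: toluene, 100 °C, 24 h
Reagents that add atoms: none
Why: Wittig olefination of the acetal-activated ketone with a stabilised formyl ylide gives the trisubstituted enal mainly as the E isomer, and any Z isomer converges to the same product in step 2.

Step 2
Reactants: 3 (2E)-4,4-dimethoxy-3-methylbut-2-enal
Product: 4 (3R)-4,4-dimethoxy-3-methylbutanal
Conditions: (S)-2-tert-butyl-3-methylimidazolidin-4-one·Cl3CCO2H (20 mol%), Hantzsch ester (diethyl 2,6-dimethyl-1,4-dihydropyridine-3,5-dicarboxylate, 1.2 equiv), CHCl3, −30 °C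
Reagents that add atoms: none
Why: Organocatalytic iminium transfer hydrogenation (MacMillan-type enal reduction), in which the imidazolidinone shields one face of the iminium ion so that hydride from the dihydropyridine sets C3 as R (the future C6 of the side chain); the catalyst enantiomer is chosen by analogy with the known sense for β-methyl enals.

Step 3
Reactants: 4 (3R)-4,4-dimethoxy-3-methylbutanal; 5 [2-(2-methyl-1,3-dioxolan-2-yl)ethyl]triphenylphosphonium bromide
Product: 7 2-[(2Z,5R)-6,6-dimethoxy-5-methylhex-2-en-1-yl]-2-methyl-1,3-dioxolane, via phosphorus ylide 6 (not isolated)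
Conditions: 5, NaN(SiMe3)2, THF, −78 °C; then 4, −78 °C → rt
Reagents that add atoms: none
Why: Wittig olefination with a non-stabilised ylide appends the four-carbon masked methyl ketone without touching the stereocentre (β to the aldehyde), and the alkene geometry is irrelevant because the alkene is hydrogenated next.

Step 4
Reactants: 7 2-[(2Z,5R)-6,6-dimethoxy-5-methylhex-2-en-1-yl]-2-methyl-1,3-dioxolane
Product: 9 (2R)-2-methyl-7-oxooctanal, via saturated bis-acetal 8 (not isolated)
Conditions: H2 (1 atm), Pd/C, EtOAc, rt; filter; then 1 M HCl, THF, 0 °C → rt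
Reagents that add atoms: water, O
Why: Catalytic hydrogenation of the disubstituted alkene followed by cold, brief acid hydrolysis of both acetals gives the keto aldehyde without epimerising the α-methyl aldehyde.

Step 5
Reactants: 9 (2R)-2-methyl-7-oxooctanal; 10 2-(triphenylphosphoranylidene)propanal
Product: 11 (2E,4R)-2,4-dimethyl-9-oxodec-2-enal
Conditions: toluene, 90 °C
Reagents that add atoms: none
Why: Wittig olefination with a stabilised ylide reacts only at the aldehyde (not the methyl ketone), gives the E-trisubstituted enal, and being base-free leaves the α-stereocentre intact.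

Step 6
Reactants: 11 (2E,4R)-2,4-dimethyl-9-oxodec-2-enal; 12 malonic acid
Product: 14 (2E,4E,6R)-4,6-dimethyl-11-oxododeca-2,4-dienoic acid, via alkylidenemalonic acid 13 (not isolated)
Conditions: pyridine, 75 °C (no secondary amine)
Reagents that add atoms: none
Why: Knoevenagel condensation with Doebner decarboxylation gives the (2E,4E)-dienoic acid directly; the ketone does not condense, and without a secondary amine no dienamine can form to epimerise C6.

Step 7
Reactants: 14 (2E,4E,6R)-4,6-dimethyl-11-oxododeca-2,4-dienoic acid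
Product: 15 (2E,4E,6R,11S)-11-hydroxy-4,6-dimethyldodeca-2,4-dienoic acid
Conditions: (S)-selective NADPH-dependent ketoreductase, NADP+ (cat.), iPrOH (10 vol%), KH2PO4/K2HPO4 buffer pH 7, 30 °C
Reagents that add atoms: none
Why: Biocatalytic asymmetric ketone reduction, in which a Prelog-selective ketoreductase delivers hydride to the Re face of the methyl n-alkyl ketone to give the 11S alcohol, the carboxylate keeping the substrate in the aqueous phase and the dienoate untouched.

Step 8
Reactants: 15 (2E,4E,6R,11S)-11-hydroxy-4,6-dimethyldodeca-2,4-dienoic acid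
Product: 17 (2E,4E,6R,11S)-11-[(tert-butyldimethylsilyl)oxy]-4,6-dimethyldodeca-2,4-dienoic acid, via silyl ester 16 (not isolated)
Conditions: TBSCl (2.5 equiv), imidazole, DMF, rt; then THF, 10% aq. citric acid, rt
Reagents that add atoms: tert-butyldimethylsilyl chloride, CC(C)(C)[Si](C)(C)Cl
Why: Silylation of both the alcohol and the acid followed by selective hydrolysis of the labile silyl ester leaves the secondary TBS ether, which masks the alcohol from the acyl-transfer catalyst of step 12.

Step 9
Reactants: 18 (2E)-4-bromobut-2-enoic acid; 19 2,4,6-trichlorophenol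
Product: 20 2,4,6-trichlorophenyl (2E)-4-bromobut-2-enoate
Conditions: DCC, CH2Cl2, 0 °C → rt
Reagents that add atoms: none
Why: Carbodiimide esterification of an acidic phenol gives the activated aryl ester without any nucleophilic amine that could displace the allylic bromide.

Step 10
Reactants: 17 (2E,4E,6R,11S)-11-[(tert-butyldimethylsilyl)oxy]-4,6-dimethyldodeca-2,4-dienoic acid; 20 2,4,6-trichlorophenyl (2E)-4-bromobut-2-enoate
Product: 21 2,4,6-trichlorophenyl (2E)-4-{[(2E,4E,6R,11S)-11-[(tert-butyldimethylsilyl)oxy]-4,6-dimethyldodeca-2,4-dienoyl]oxy}but-2-enoate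
Conditions: Cs2CO3 (0.55 equiv), DMF, 0 °C → rt
Reagents that add atoms: none
Why: SN2 O-alkylation of the caesium carboxylate by the allylic bromide is fast, and the hindered trichlorophenyl ester is not attacked by the carboxylate.

Step 11
Reactants: 22 tert-butyl (2E)-but-2-enoate
Product: 23 tert-butyl (2E)-4-oxobut-2-enoate
Conditions: SeO2, 1,4-dioxane, reflux
Reagents that add atoms: selenium dioxide, O=[Se]=O
Why: Riley allylic oxidation of the γ-methyl group of the crotonate gives the γ-oxo enoate with the E alkene retained.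

Step 12
Reactants: 21 2,4,6-trichlorophenyl (2E)-4-{[(2E,4E,6R,11S)-11-[(tert-butyldimethylsilyl)oxy]-4,6-dimethyldodeca-2,4-dienoyl]oxy}but-2-enoate; 23 tert-butyl (2E)-4-oxobut-2-enoate (1.5 equiv)
Product: 24 tert-butyl (2E)-3-[(2S,3S)-3-{[(2E,4E,6R,11S)-11-[(tert-butyldimethylsilyl)oxy]-4,6-dimethyldodeca-2,4-dienoyl]oxy}-6-oxo-3,6-dihydro-2H-pyran-2-yl]prop-2-enoate
Conditions: HyperBTM (20 mol%; the enantiomer that furnishes the drawn configuration, assigned from the first run), iPr2NEt (1.0 equiv), CH2Cl2, −40 → −10 °C; AcOH quench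
Reagents that add atoms: none
Why: Proposed new method: the isothiourea is acylated by 21 with loss of trichlorophenoxide, the aryloxide/amine removes the γ-hydrogen (acidified by the acyl ammonium and the γ-acyloxy group) to give a γ-acyloxy ammonium dienolate held planar by the S···O contact, this adds through its γ-carbon to the aldehyde of 23 on the face away from the catalyst phenyl group in a closed endo [4+2]-like arrangement (alkenyl group of the aldehyde over the dienolate, acyloxy group outward) that should give the cis pair (5S,6S by choice of catalyst enantiomer), and the alkoxide then lactonises onto the acyl ammonium, closing the ring and releasing the catalyst; the closest known reaction type is the formal [4+2] (vinylogous aldol–lactonisation) of Lewis-base-bound dienolates (vinylketene/cinchona, azolium and ammonium dienolates) with activated aldehydes and ketones to 5,6-dihydropyran-2-ones, and what is new is the γ-acyloxy dienolate creating the second, oxygenated stereocentre, the enal acceptor, and isothiourea turnover by lactonisation.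

Step 13
Reactants: 24 tert-butyl (2E)-3-[(2S,3S)-3-{[(2E,4E,6R,11S)-11-[(tert-butyldimethylsilyl)oxy]-4,6-dimethyldodeca-2,4-dienoyl]oxy}-6-oxo-3,6-dihydro-2H-pyran-2-yl]prop-2-enoate
Product: 25 (2E)-3-[(2S,3S)-3-{[(2E,4E,6R,11S)-11-hydroxy-4,6-dimethyldodeca-2,4-dienoyl]oxy}-6-oxo-3,6-dihydro-2H-pyran-2-yl]prop-2-enoic acid (CNP0107712.2)
Conditions: CF3CO2H/H2O (9:1), 0 °C → rt; evaporate with toluene
Reagents that add atoms: none
Why: Acidolysis removes the tert-butyl ester and the secondary TBS ether in one operation, and the 5-acyloxy lactone, which would eliminate to a 2-pyranone under basic deprotection, is stable to acid.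

## Compound list

1 | 1,1-dimethoxypropan-2-one | CC(=O)C(OC)OC | starting material
2 | (triphenylphosphoranylidene)acetaldehyde | O=CC=P(c1ccccc1)(c1ccccc1)c1ccccc1 | starting material
3 | (2E)-4,4-dimethoxy-3-methylbut-2-enal | COC(OC)/C(C)=C/C=O | intermediate
4 | (3R)-4,4-dimethoxy-3-methylbutanal | COC(OC)[C@H](C)CC=O | intermediate
5 | [2-(2-methyl-1,3-dioxolan-2-yl)ethyl]triphenylphosphonium bromide | CC1(CC[P+](c2ccccc2)(c2ccccc2)c2ccccc2)OCCO1.[Br-] | starting material
6 | [2-(2-methyl-1,3-dioxolan-2-yl)ethylidene]triphenylphosphorane (ylide) | CC1(CC=P(c2ccccc2)(c2ccccc2)c2ccccc2)OCCO1 | intermediate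
7 | 2-[(2Z,5R)-6,6-dimethoxy-5-methylhex-2-en-1-yl]-2-methyl-1,3-dioxolane | COC(OC)[C@H](C)C/C=C\CC1(C)OCCO1 | intermediate
8 | 2-[(5R)-6,6-dimethoxy-5-methylhexyl]-2-methyl-1,3-dioxolane | COC(OC)[C@H](C)CCCCC1(C)OCCO1 | intermediate
9 | (2R)-2-methyl-7-oxooctanal | O=C[C@H](C)CCCCC(C)=O | intermediate
10 | 2-(triphenylphosphoranylidene)propanal | CC(C=O)=P(c1ccccc1)(c1ccccc1)c1ccccc1 | starting material
11 | (2E,4R)-2,4-dimethyl-9-oxodec-2-enal | CC(/C=O)=C\[C@H](C)CCCCC(C)=O | intermediate
12 | malonic acid | OC(=O)CC(=O)O | starting material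
13 | 2-[(2E,4R)-2,4-dimethyl-9-oxodec-2-en-1-ylidene]propanedioic acid | CC(/C=C(C(=O)O)C(=O)O)=C\[C@H](C)CCCCC(C)=O | intermediate
14 | (2E,4E,6R)-4,6-dimethyl-11-oxododeca-2,4-dienoic acid | CC(/C=C/C(=O)O)=C\[C@H](C)CCCCC(C)=O | intermediate
15 | (2E,4E,6R,11S)-11-hydroxy-4,6-dimethyldodeca-2,4-dienoic acid | CC(/C=C/C(=O)O)=C\[C@H](C)CCCC[C@H](C)O | intermediate
16 | tert-butyldimethylsilyl (2E,4E,6R,11S)-11-[(tert-butyldimethylsilyl)oxy]-4,6-dimethyldodeca-2,4-dienoate | CC(/C=C/C(=O)O[Si](C)(C)C(C)(C)C)=C\[C@H](C)CCCC[C@H](C)O[Si](C)(C)C(C)(C)C | intermediate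
17 | (2E,4E,6R,11S)-11-[(tert-butyldimethylsilyl)oxy]-4,6-dimethyldodeca-2,4-dienoic acid | CC(/C=C/C(=O)O)=C\[C@H](C)CCCC[C@H](C)O[Si](C)(C)C(C)(C)C | intermediate
18 | (2E)-4-bromobut-2-enoic acid | OC(=O)/C=C/CBr | starting material
19 | 2,4,6-trichlorophenol | Oc1c(Cl)cc(Cl)cc1Cl | starting material
20 | 2,4,6-trichlorophenyl (2E)-4-bromobut-2-enoate | BrC/C=C/C(=O)Oc1c(Cl)cc(Cl)cc1Cl | intermediate
21 | 2,4,6-trichlorophenyl (2E)-4-{[(2E,4E,6R,11S)-11-[(tert-butyldimethylsilyl)oxy]-4,6-dimethyldodeca-2,4-dienoyl]oxy}but-2-enoate | CC(/C=C/C(=O)OC/C=C/C(=O)Oc1c(Cl)cc(Cl)cc1Cl)=C\[C@H](C)CCCC[C@H](C)O[Si](C)(C)C(C)(C)C | intermediate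
22 | tert-butyl (2E)-but-2-enoate | C/C=C/C(=O)OC(C)(C)C | starting material
23 | tert-butyl (2E)-4-oxobut-2-enoate | O=C/C=C/C(=O)OC(C)(C)C | intermediate
24 | tert-butyl (2E)-3-[(2S,3S)-3-{[(2E,4E,6R,11S)-11-[(tert-butyldimethylsilyl)oxy]-4,6-dimethyldodeca-2,4-dienoyl]oxy}-6-oxo-3,6-dihydro-2H-pyran-2-yl]prop-2-enoate | CC(/C=C/C(=O)O[C@H]1C=CC(=O)O[C@H]1/C=C/C(=O)OC(C)(C)C)=C\[C@H](C)CCCC[C@H](C)O[Si](C)(C)C(C)(C)C | intermediate
25 | (2E)-3-[(2S,3S)-3-{[(2E,4E,6R,11S)-11-hydroxy-4,6-dimethyldodeca-2,4-dienoyl]oxy}-6-oxo-3,6-dihydro-2H-pyran-2-yl]prop-2-enoic acid (CNP0107712.2) | CC(/C=C/C(=O)O[C@H]1C=CC(=O)O[C@H]1/C=C/C(=O)O)=C\[C@H](C)CCCC[C@H](C)O | target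

## Step count and risk

Total step count: 13. Longest linear sequence: 11 steps (steps 1–8, 10, 12, 13); steps 9 and 11 are one-step side branches.

**Step 12 (the proposed new annulation).** It may give the trans lactone, attack through the α-carbon (β-lactone), add to the enoate of 23 in Michael fashion, or lose the 5-acyloxy group from the product to give a 2-pyranone under the basic conditions. The fallback uses known chemistry, sets out from 23 and 17 and comes back at 24. L-Proline (20 mol%, DMF, 4 °C) catalyses the anti-selective cross-aldol addition of commercial (tert-butyldimethylsilyloxy)acetaldehyde (slow addition) to 23 and gives tert-butyl (2E,4S,5S)-5-[(tert-butyldimethylsilyl)oxy]-4-hydroxy-6-oxohex-2-enoate F1. Still–Gennari olefination of the aldehyde (methyl bis(2,2,2-trifluoroethyl)phosphonoacetate, KN(SiMe3)2, 18-crown-6, THF, −78 °C) gives 1-tert-butyl 8-methyl (2E,4S,5R,6Z)-5-[(tert-butyldimethylsilyl)oxy]-4-hydroxyocta-2,6-dienedioate F2. This lactonises (PPTS, toluene, 50 °C) to tert-butyl (2E)-3-[(2S,3R)-3-[(tert-butyldimethylsilyl)oxy]-6-oxo-3,6-dihydro-2H-pyran-2-yl]prop-2-enoate F3. HF·pyridine in THF frees the trans alcohol tert-butyl (2E)-3-[(2S,3R)-3-hydroxy-6-oxo-3,6-dihydro-2H-pyran-2-yl]prop-2-enoate F4. Mitsunobu esterification of F4 with acid 17 (PPh3, DIAD, toluene, 0 °C) inverts the carbinol centre and gives the cis ester 24.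

**Step 7 (ketoreductase reduction).** The polyunsaturated keto acid may be a poor enzyme substrate, or the selectivity may fall short. The fallback sets out from 14 and comes back at 15. Acid 14 is esterified (Me3SiCHN2, MeOH/toluene) to methyl (2E,4E,6R)-4,6-dimethyl-11-oxododeca-2,4-dienoate F5. This is reduced without stereocontrol (NaBH4, MeOH, 0 °C) to methyl (2E,4E,6R,11RS)-11-hydroxy-4,6-dimethyldodeca-2,4-dienoate F6. Lipase resolution (Novozym 435, vinyl acetate, hexane) acetylates only the 11R epimer to methyl (2E,4E,6R,11R)-11-acetoxy-4,6-dimethyldodeca-2,4-dienoate F7 and leaves methyl (2E,4E,6R,11S)-11-hydroxy-4,6-dimethyldodeca-2,4-dienoate F8, which is separated by chromatography. LiOH (THF/H2O) hydrolyses F8 to 15.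

**Step 1 (Wittig olefination of a ketone with the formyl ylide).** The ketone may react sluggishly, or the product enal may be homologated further. The fallback sets out from 1 and comes back at 3. Horner–Wadsworth–Emmons reaction of 1 with diethyl (cyanomethyl)phosphonate (NaH, THF) gives (2E)-4,4-dimethoxy-3-methylbut-2-enenitrile F9 (E/Z mixture, acceptable because step 2 is stereoconvergent). Reduction with iBu2AlH (toluene, −78 °C) and buffered aqueous hydrolysis of the imine gives 3.

## Further compounds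

F1 | step 12 | tert-butyl (2E,4S,5S)-5-[(tert-butyldimethylsilyl)oxy]-4-hydroxy-6-oxohex-2-enoate | CC(C)(C)[Si](C)(C)O[C@@H]([C@@H](O)/C=C/C(=O)OC(C)(C)C)C=O
F2 | step 12 | 1-tert-butyl 8-methyl (2E,4S,5R,6Z)-5-[(tert-butyldimethylsilyl)oxy]-4-hydroxyocta-2,6-dienedioate | CC(C)(C)[Si](C)(C)O[C@@H]([C@@H](O)/C=C/C(=O)OC(C)(C)C)/C=C\C(=O)OC
F3 | step 12 | tert-butyl (2E)-3-[(2S,3R)-3-[(tert-butyldimethylsilyl)oxy]-6-oxo-3,6-dihydro-2H-pyran-2-yl]prop-2-enoate | CC(C)(C)[Si](C)(C)O[C@@H]1C=CC(=O)O[C@H]1/C=C/C(=O)OC(C)(C)C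
F4 | step 12 | tert-butyl (2E)-3-[(2S,3R)-3-hydroxy-6-oxo-3,6-dihydro-2H-pyran-2-yl]prop-2-enoate | O[C@@H]1C=CC(=O)O[C@H]1/C=C/C(=O)OC(C)(C)C
F5 | step 7 | methyl (2E,4E,6R)-4,6-dimethyl-11-oxododeca-2,4-dienoate | CC(/C=C/C(=O)OC)=C\[C@H](C)CCCCC(C)=O
F6 | step 7 | methyl (2E,4E,6R,11RS)-11-hydroxy-4,6-dimethyldodeca-2,4-dienoate | CC(/C=C/C(=O)OC)=C\[C@H](C)CCCCC(C)O
F7 | step 7 | methyl (2E,4E,6R,11R)-11-acetoxy-4,6-dimethyldodeca-2,4-dienoate | CC(/C=C/C(=O)OC)=C\[C@H](C)CCCC[C@@H](C)OC(C)=O
F8 | step 7 | methyl (2E,4E,6R,11S)-11-hydroxy-4,6-dimethyldodeca-2,4-dienoate | CC(/C=C/C(=O)OC)=C\[C@H](C)CCCC[C@H](C)O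
F9 | step 1 | (2E)-4,4-dimethoxy-3-methylbut-2-enenitrile | COC(OC)/C(C)=C/C#N
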